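## Retrosynthetic overview
1. The C14 aldehyde comes from oxidation of a 2,3-epoxy alcohol, and the oxirane (the last ring formed) comes from Sharpless epoxidation of a C14 allylic alcohol.
2. The C14–OH comes from SeO2 allylic oxidation of the C10 methyl group. Its ene/[2,3] mechanism places C14 trans to C2, which is the cis-in-ring olefin.
3. The ten-membered carbocycle (the first ring formed) comes from RCM closing C1=C10 of an acyclic triene diacetate.
4. In the C6/C7/C8 triad, an Evans syn-aldol sets C7 and C8, and an OH-directed 1,3-anti reduction of a C6 enone sets C6.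
5. The C5–C6 bond comes from a Weinreb ketone synthesis with an (E)-alkenyllithium made by carboalumination of an enyne.

Assumptions: compounds 3 and 6 are bought as catalogue chemicals. Germacrane numbering is used throughout: C1/C10 are the oxirane carbons, C14 is the CHO, C4=C5 is the olefin carrying CH3-15, C6 and C8 bear OAc, and C7 bears iPr.

## Route

**Step 1**
Reactants: 1, 3-methylbut-3-en-1-ol
Product: 2, 3-methylbut-3-enal
Conditions: DMP, NaHCO3, CH2Cl2, 0 °C to rt; silica plug; used at once as a solution
Reagents that add atoms: none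
Why: Dess–Martin oxidation is neutral and amine-free, so the β,γ-unsaturated aldehyde forms without slipping into conjugation.

**Step 2**
Reactants: 3, (4S)-4-benzyl-3-(3-methylbutanoyl)oxazolidin-2-one; 2, 3-methylbut-3-enal
Product: 4, (4S)-4-benzyl-3-[(2S,3R)-3-hydroxy-5-methyl-2-(propan-2-yl)hex-5-enoyl]oxazolidin-2-one
Conditions: n-Bu2BOTf, Et3N, CH2Cl2, 0 °C; add 2 at −78 °C, warm to 0 °C; pH 7 buffer, MeOH, 30% H2O2
Reagents that add atoms: none
Why: In this Evans boron syn-aldol, the (Z)-boron enolate reacts through a Zimmerman–Traxler chair on the face away from the benzyl group, setting C7 (S) and C8 (R) with iPr and OH syn.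

**Step 3**
Reactants: 4, aldol adduct
Product: 5, (2S,3R)-3-hydroxy-N-methoxy-N,5-dimethyl-2-(propan-2-yl)hex-5-enamide
Conditions: MeNH(OMe)·HCl, AlMe3, CH2Cl2, −20 °C to rt
Reagents that add atoms: N,O-dimethylhydroxylamine hydrochloride, CNOC.Cl
Why: In this Weinreb transamidation, the aluminium amide is directed by the free β-alkoxide to the exocyclic carbonyl, releasing the auxiliary without epimerising C7.

**Step 4**
Reactants: 6, hex-1-en-5-yne
Product: 7, (1E)-1-iodo-2-methylhexa-1,5-diene
Conditions: AlMe3, Cp2ZrCl2 (0.25 equiv), CH2Cl2, 0 °C to rt; then I2, THF, −30 °C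
Reagents that add atoms: trimethylaluminium, C[Al](C)C; iodine, II
Why: Negishi Zr-catalysed carboalumination adds Me–Al syn to the alkyne much faster than to the alkene, and iodinolysis with retention fixes the (E)-C4=C5 geometry.

**Step 5**
Reactants: 5, Weinreb amide; 7, alkenyl iodide
Product: 8, (4R,5S,7E)-4-hydroxy-2,8-dimethyl-5-(propan-2-yl)dodeca-1,7,11-trien-6-one
Conditions: 7, t-BuLi (2 equiv per iodide), Et2O, −78 °C; add to 5 pre-treated with i-PrMgCl (1 equiv), THF; −78 to 0 °C; aq NH4Cl
Reagents that add atoms: none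
Why: In this Weinreb–Nahm ketone synthesis, Li–I exchange retains the olefin geometry, and the chelated tetrahedral intermediate stops over-addition and shields C7 until the quench.

**Step 6**
Reactants: 8, β-hydroxy enone
Product: 9, (4R,5S,6R,7E)-2,8-dimethyl-5-(propan-2-yl)dodeca-1,7,11-triene-4,6-diol
Conditions: Me4NBH(OAc)3, MeCN/AcOH 1:1, −35 to −20 °C
Reagents that add atoms: none
Why: In this Evans–Saksena reduction, the C8 alkoxy-acetoxyborohydride delivers hydride intramolecularly through a chair to give only 1,2-reduction and the 1,3-anti diol, setting C6 (R).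

**Step 7**
Reactants: 9, anti-diol
Product: 10, (4R,5S,6R,7E)-2,8-dimethyl-5-(propan-2-yl)dodeca-1,7,11-triene-4,6-diyl diacetate
Conditions: Ac2O, pyridine, DMAP, CH2Cl2, rt
Reagents that add atoms: acetic anhydride, CC(=O)OC(C)=O
Why: DMAP-catalysed acylation installs both natural acetates with retention at C6 and C8, so no protecting groups are needed in the route.

**Step 8**
Reactants: 10, triene diacetate
Product: 11, (6R,7S,8R)-germacra-1(10)Z,4E-diene-6,8-diyl diacetate, i.e. (1R,2E,6Z,9R,10S)-3,7-dimethyl-10-(propan-2-yl)cyclodeca-2,6-diene-1,9-diyl diacetate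
Conditions: Hoveyda–Grubbs II (2 × 7.5 mol %), 1,4-benzoquinone (20 mol %), toluene, 0.5 mM, 80 °C, Ar sparge, slow addition
Reagents that add atoms: none
Why: In this ring-closing metathesis, Ru loads on the monosubstituted olefin and closes onto the methallyl group with loss of ethylene. The trisubstituted cis-in-ring product is inert to re-opening, and any 1(10)E isomer converges in step 9.

**Step 9**
Reactants: 11, cyclodecadiene diacetate
Product: 12, (6R,7S,8R)-14-hydroxygermacra-1(10)E,4E-diene-6,8-diyl diacetate (C14 trans to C2, C2 cis to C9)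
Conditions: SeO2 (0.5 equiv), t-BuOOH (decane), CH2Cl2, 0 °C to rt; then NaBH4, CeCl3·7H2O, MeOH, 0 °C to return any enal to the alcohol
Reagents that add atoms: selenium dioxide, O=[Se]=O; tert-butyl hydroperoxide, CC(C)(C)OO
Why: In this Sharpless–Umbreit allylic oxidation (ene, then [2,3]-shift), SeO2 attacks the more electron-rich C1=C10 olefin because C4=C5 is deactivated by the allylic OAc and C9–H by the β-OAc. It hydroxylates C14 with the CH2OH trans to C2, as is known for C10-methyl germacranes.

**Step 10**
Reactants: 12, allylic alcohol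
Product: 13, (1R,6R,7S,8R,10R)-1,10-epoxy-14-hydroxygermacr-4E-ene-6,8-diyl diacetate
Conditions: Ti(Oi-Pr)4 (1.0 equiv), D-(−)-DET (1.2 equiv), t-BuOOH (decane), 4 Å MS, CH2Cl2, −25 °C
Reagents that add atoms: tert-butyl hydroperoxide, CC(C)(C)OO
Why: Katsuki–Sharpless epoxidation touches only the olefin bearing the free allylic OH. D-(−)-tartrate gives the (2R,3R)-type epoxy alcohol from this (E)-2,3-disubstituted allylic alcohol, setting C1 (R) and C10 by syn addition with C2 and C9 cis.

**Step 11**
Reactants: 13, epoxy alcohol
Product: 14, (1R,6R,7S,8R,10S)-6,8-diacetoxy-1,10-epoxygermacr-4E-en-14-al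
Conditions: DMP, NaHCO3, CH2Cl2, 0 °C to rt
Reagents that add atoms: none
Why: Buffered Dess–Martin oxidation converts the primary alcohol to the aldehyde without opening the oxirane. C10 is quaternary and cannot epimerise, and its descriptor changes from R to S only because CHO outranks C1.

Stereochemistry bookkeeping:
- C7 and C8 are set in step 2.
- C6 is set in step 6.
- The 4E olefin geometry is set in step 4.
- The C1=C10 geometry is set in steps 8 and 9.
- C1 and C10 are set in step 10.

## Compound list
| No. | Name | SMILES | Role |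
|---|---|---|---|
| 1 | 3-methylbut-3-en-1-ol | C=C(C)CCO | starting material |
| 2 | 3-methylbut-3-enal | C=C(C)CC=O | intermediate |
| 3 | (4S)-4-benzyl-3-(3-methylbutanoyl)oxazolidin-2-one | CC(C)CC(=O)N1[C@@H](Cc2ccccc2)COC1=O | starting material |
| 4 | Evans syn-aldol adduct (2S,3R) | C=C(C)C[C@@H](O)[C@@H](C(=O)N1[C@@H](Cc2ccccc2)COC1=O)C(C)C | intermediate |
| 5 | (2S,3R)-β-hydroxy Weinreb amide | C=C(C)C[C@@H](O)[C@@H](C(=O)N(C)OC)C(C)C | intermediate |
| 6 | hex-1-en-5-yne | C=CCCC#C | starting material |
| 7 | (1E)-1-iodo-2-methylhexa-1,5-diene | I/C=C(\C)CCC=C | intermediate |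
| 8 | (4R,5S,7E)-β-hydroxy enone | C=C(C)C[C@@H](O)[C@@H](C(=O)/C=C(\C)CCC=C)C(C)C | intermediate |
| 9 | (4R,5S,6R,7E)-anti-diol | C=C(C)C[C@@H](O)[C@@H]([C@H](O)/C=C(\C)CCC=C)C(C)C | intermediate |
| 10 | triene diacetate | C=C(C)C[C@@H](OC(C)=O)[C@@H]([C@H](OC(C)=O)/C=C(\C)CCC=C)C(C)C | intermediate |
| 11 | germacra-1(10)Z,4E-diene-6,8-diyl diacetate | CC(=O)O[C@@H]1/C=C(\C)CC/C=C(/C)C[C@@H](OC(C)=O)[C@@H]1C(C)C | intermediate |
| 12 | 14-hydroxy diene diacetate | CC(=O)O[C@@H]1/C=C(\C)CC/C=C(/CO)C[C@@H](OC(C)=O)[C@@H]1C(C)C | intermediate |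
| 13 | 1,10-epoxy-14-ol diacetate | CC(=O)O[C@@H]1/C=C(\C)CC[C@H]2O[C@@]2(CO)C[C@@H](OC(C)=O)[C@@H]1C(C)C | intermediate |
| 14 | (1R,6R,7S,8R,10S)-6,8-diacetoxy-1,10-epoxygermacr-4E-en-14-al | CC(=O)O[C@@H]1/C=C(\C)CC[C@H]2O[C@@]2(C=O)C[C@@H](OC(C)=O)[C@@H]1C(C)C | target |

## Summary
Total steps: 11.
Longest linear sequence: 10 (steps 1, 2, 3, 5, 6, 7, 8, 9, 10, 11).

The three steps most likely to fail:
1. **Step 8, RCM to the strained (E,Z)-cyclodecadiene.** The risks are oligomerisation or no closure. Fallback: close the ring at C5–C6 instead.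
   - Cross-metathesise the methallyl end of O-silylated 5 with the terminal olefin of 7. The geometry does not matter because step 9 resets it.
   - Reduce the amide to the C6 aldehyde with DIBAL-H.
   - Cyclise by intramolecular Nozaki–Hiyama–Kishi coupling (CrCl2/NiCl2).
   - Oxidise C6 and apply the OH-directed anti reduction to secure its configuration.
2. **Step 9, site selectivity of SeO2.** Oxidation could occur at C9, C2 or C3 instead of C14. Fallback: carry the C14 oxygen from the start. Run the Evans aldol with 3-[(tert-butyldimethylsilyloxy)methyl]but-3-enal, so that RCM gives the C14 silyl ether, and release 12 with HF·pyridine.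
3. **Step 10, Sharpless epoxidation on the macrocycle.** The reagent may be mismatched with the ring's peripheral face, or Ti may promote transannular opening. Fallback: switch to nucleophilic epoxidation. Oxidise 12 to the enal with MnO2, then apply iminium-catalysed H2O2 epoxidation for α-branched enals (cinchona primary amine with a chiral phosphoric acid). This gives 14 directly, with the face chosen by the catalyst enantiomer.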